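The pyrrole carbons C2, C3, C4 and C5, the formyl carbon on C2 and the nonadecyl chain on C5 form one unbranched C24 chain. In it the four ring carbons stand at the oxidation level of a conjugated diyne, and N1, bridging C2 and C5, is the only atom outside the chain.
Retrosynthetic cuts, in order: aldehyde back to its diethyl acetal; N1–C2 and N1–C5 together, which releases ammonia and a linear 2,4-diyne acetal; the central C3–C4 bond between the two alkynes; the bond from C5 to the first carbon of the nonadecyl chain.
Forward, the chain is joined first: acetylide alkylation gives the C21 terminal alkyne, and copper-catalysed coupling with the brominated C3 alkynyl acetal completes the C24 diyne.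
The single ring then arises in one operation when ammonia adds twice across the diyne, and dilute acid finally uncovers the aldehyde.
The target has no stereocentre and no configured double bond, so no stereochemical control is required.

Key step: step 4

Remark: the open-chain compounds are numbered from the acetal carbon (C1), so chain carbons C2 to C5 become ring carbons C2 to C5. The four starting materials are taken to be catalogue chemicals.

Step 1
Reactants: 1 1-bromononadecane; 2 lithium acetylide ethylenediamine complex
Product: 3 henicos-1-yne
Conditions: LiC≡CH·H2NCH2CH2NH2 (1.5 equiv), DMSO–THF, 0 °C to rt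
Reagents that add atoms: none
Why: Acetylide alkylation (SN2), in which an unbranched primary bromide is displaced by the amine-stabilised lithium acetylide in a dipolar aprotic medium, is a standard entry to long-chain 1-alkynes, and THF as cosolvent keeps the waxy bromide in solution.

Step 2
Reactants: 4 3,3-diethoxyprop-1-yne
Product: 5 3-bromo-1,1-diethoxyprop-2-yne
Conditions: NBS (1.1 equiv), AgNO3 (10 mol%), acetone, rt, dark
Reagents that add atoms: N-bromosuccinimide, O=C1CCC(=O)N1Br
Why: Silver-catalysed electrophilic bromination of a terminal alkyne with NBS runs under essentially neutral conditions, so only the acetylenic C–H bond reacts and the diethyl acetal should stay intact.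

Step 3
Reactants: 3 henicos-1-yne; 5 3-bromo-1,1-diethoxyprop-2-yne
Product: 6 1,1-diethoxytetracosa-2,4-diyne
Conditions: CuCl (10 mol%), NH2OH·HCl (30 mol%), n-BuNH2 (3 equiv), THF–MeOH, 0 °C to rt, slow addition of 5 (1.2 equiv)
Reagents that add atoms: none
Why: In this Cadiot–Chodkiewicz coupling the terminal alkyne is cuprated by monovalent copper in the amine medium and joins the electron-poor bromoalkyne to form C3–C4, while hydroxylamine keeps the copper reduced and so holds back oxidative homocoupling, the basic medium protects the acetal, and the two possible symmetrical diynes differ enough in polarity from 6 to be removed on triethylamine-buffered silica.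

Step 4
Reactants: 6 1,1-diethoxytetracosa-2,4-diyne; 7 ammonia
Product: 9 2-(diethoxymethyl)-5-nonadecyl-1H-pyrrole, via aminoenyne 8 (not isolated)
Conditions: CuCl (15 mol%), NH3 (condensed, about 40 equiv), EtOH–1,4-dioxane, steel autoclave under argon, 120 °C; basic work-up (aq NH3 wash, K2CO3), crude product used at once
Reagents that add atoms: none
Why: CuCl dissolves in the ammonia-rich medium as an ammine complex of monovalent copper that π-activates the diyne, and ammonia adds first to the outer carbon C5, the less hindered terminus and the one from which the developing negative charge is relayed through C4 to C2 next to the inductively withdrawing acetal carbon; protonation gives aminoenyne 8 and forms N1–C5. Enamine–imine tautomerism lets the C4=C5 geometry settle with nitrogen on the side of the remaining triple bond, whose far carbon C2 is then attacked in a 5-endo-dig closure that forms N1–C2, and proton shifts aromatise the ring in a redox-neutral process that loses no atom. The closest known reaction type is this very one, the CuCl-catalysed double hydroamination of conjugated 1,3-diynes by ammonia or primary amines to 2,5-disubstituted pyrroles, used here on a new diyne. No stereocentre is created. The selectivity needed is attack at the two outer diyne carbons instead of the inner ones, and the substrate secures it because only outer attack keeps the new enamine conjugated with the second alkyne and sets up a five-membered ring, while a first attack at C2 in place of C5 would still converge on 9. The acetal should be safe because the medium is basic, CuCl is too weak a Lewis acid to ionise a propargylic C–O bond (the reason for passing over cationic complexes of monovalent gold), ethanol as cosolvent makes alkoxy exchange degenerate, and any ethoxy-to-amino exchange at C1 stays at the aldehyde oxidation level and is erased in step 5.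

Step 5
Reactants: 9 2-(diethoxymethyl)-5-nonadecyl-1H-pyrrole
Product: 10 5-nonadecyl-1H-pyrrole-2-carbaldehyde (target, CNP0218351.0)
Conditions: 0.5 M aq HCl, THF, 0 °C to rt
Reagents that add atoms: water, O
Why: Acid-catalysed acetal hydrolysis should be very fast here because the pyrrole nitrogen pushes out ethanol through an azafulvenium ion, the product is an acid-stable vinylogous formamide, and both α-positions are substituted, which limits self-condensation.

Compound list
1 | 1-bromononadecane | CCCCCCCCCCCCCCCCCCCBr | starting material
2 | lithium acetylide ethylenediamine complex | [Li+].[C-]#C.NCCN | starting material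
3 | henicos-1-yne | CCCCCCCCCCCCCCCCCCCC#C | intermediate
4 | 3,3-diethoxyprop-1-yne | C#CC(OCC)OCC | starting material
5 | 3-bromo-1,1-diethoxyprop-2-yne | BrC#CC(OCC)OCC | intermediate
6 | 1,1-diethoxytetracosa-2,4-diyne | CCCCCCCCCCCCCCCCCCCC#CC#CC(OCC)OCC | intermediate
7 | ammonia | N | starting material
8 | (4Z)-1,1-diethoxytetracos-4-en-2-yn-5-amine (aminoenyne) | CCCCCCCCCCCCCCCCCCC/C(N)=C/C#CC(OCC)OCC | intermediate
9 | 2-(diethoxymethyl)-5-nonadecyl-1H-pyrrole | CCCCCCCCCCCCCCCCCCCc1ccc(C(OCC)OCC)[nH]1 | intermediate
10 | 5-nonadecyl-1H-pyrrole-2-carbaldehyde | CCCCCCCCCCCCCCCCCCCc1ccc(C=O)[nH]1 | target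

Total step count: 5. Longest linear sequence: 4 (steps 1, 3, 4 and 5).

Steps most likely to fail

Step 4. The first N–H addition may be too slow, because ammonia crowds the copper centre and is only a modest nucleophile toward an alkyl-substituted diyne. Thermal oligomerisation of the diyne or addition at an inner carbon could then take over. The fallback sets out from 6 and returns at 10. It forms the same N1–C2 and N1–C5 bonds but brings the nitrogen in as a cleavable primary amine, the best documented nucleophile class for this cyclisation.
- Heating 6 with 2,4-dimethoxybenzylamine and CuCl in dioxane at 100 °C should give 1-(2,4-dimethoxybenzyl)-2-(diethoxymethyl)-5-nonadecyl-1H-pyrrole F1.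
- Dilute aqueous HCl in THF should convert it into 1-(2,4-dimethoxybenzyl)-5-nonadecyl-1H-pyrrole-2-carbaldehyde F2.
- Warming in trifluoroacetic acid with excess anisole should release the electron-rich benzyl group as a stabilised cation, which anisole traps, leaving 10.

Step 3. Homocoupling of either partner may compete, through halogen–copper exchange or adventitious oxidation to divalent copper. Poor mixing of the waxy alkyne with the polar amine medium could also erode the cross-coupling. The fallback sets out from 1 and returns at 6. It avoids any alkyne–alkyne coupling by buying the four-carbon diyne unit intact, and it bypasses steps 1 and 2 as well.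
- 1,4-Bis(trimethylsilyl)buta-1,3-diyne is monodesilylated with MeLi·LiBr in THF to lithium 4-(trimethylsilyl)buta-1,3-diyn-1-ide F3.
- This is alkylated with 1 in THF–DMPU to trimethyl(tricosa-1,3-diyn-1-yl)silane F4.
- K2CO3 in MeOH–THF should give tricosa-1,3-diyne F5.
- EtMgBr converts it into bromo(tricosa-1,3-diyn-1-yl)magnesium F6, which on heating with triethyl orthoformate should deliver 6.

Step 2. The volatile, lachrymatory bromoalkyne may be lost on evaporation. Acid traces formed from NBS in wet acetone could open the acetal, and the product could decay on storage. The fallback sets out from 3 and returns at 6 by placing the halogen on the other fragment.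
- NBS and catalytic AgNO3 in acetone should turn 3 into non-volatile 1-bromohenicos-1-yne F7.
- This is coupled with commercial 4 as the terminal partner (CuCl, NH2OH·HCl, n-BuNH2, THF–MeOH), so that 5 is no longer needed.

Further compounds
F1 | step 4 | 1-(2,4-dimethoxybenzyl)-2-(diethoxymethyl)-5-nonadecyl-1H-pyrrole | CCCCCCCCCCCCCCCCCCCc1ccc(C(OCC)OCC)n1Cc2ccc(OC)cc2OC
F2 | step 4 | 1-(2,4-dimethoxybenzyl)-5-nonadecyl-1H-pyrrole-2-carbaldehyde | CCCCCCCCCCCCCCCCCCCc1ccc(C=O)n1Cc2ccc(OC)cc2OC
F3 | step 3 | lithium 4-(trimethylsilyl)buta-1,3-diyn-1-ide | [Li]C#CC#C[Si](C)(C)C
F4 | step 3 | trimethyl(tricosa-1,3-diyn-1-yl)silane | CCCCCCCCCCCCCCCCCCCC#CC#C[Si](C)(C)C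
F5 | step 3 | tricosa-1,3-diyne | CCCCCCCCCCCCCCCCCCCC#CC#C
F6 | step 3 | bromo(tricosa-1,3-diyn-1-yl)magnesium | CCCCCCCCCCCCCCCCCCCC#CC#C[Mg]Br
F7 | step 2 | 1-bromohenicos-1-yne | CCCCCCCCCCCCCCCCCCCC#CBr
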